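We want to know which of 4 set-ups leaves the most target, in percent of the substrate put in.

    substrate + partner → target (k1 = 0.079 /M/s)
    substrate + partner → isomer of the product A (k2 = 9.1 × 10⁻⁴ /M/s)
    substrate → decomposition product (k3 = 1.5 × 10⁻⁷ /s)
    target ⇌ isomer of the product B (K4 = 0.60, k4 = 1.1 × 10⁻⁴ /s)

in all of them: partner 50.0 mM
- Tuesday's: substrate 20 mM (fed, over 64.0 min); time 80 min; all but substrate at the start; substrate goes in evenly over 64.0 min, the run ends at 80 min
- Wednesday's: substrate 20 mM; a single well-mixed tank run continuously and read at steady state, 80 min in it on average
- Saturday's: substrate 20 mM; time 80 min; everything together in a closed stirred flask, run for 80 min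
- Monday's: substrate 20 mM; time 80 min; plug flow through a tube for 80 min, no back-mixing

- the stated concentrations are those of everything mixed, before any reaction; amounts are the same in each set-up
- the feed brings no volume worth counting
- run time (Tuesday's): 80 min

- the set-up with the highest amount of target at the outlet or at the end, in percent of the substrate put in ("none" if the first two lie within 2 percentage points) (Tuesday's / Wednesday's / Saturday's / Monday's / none)
- amount of target at the outlet or at the end, in percent of the substrate put in, Tuesday's
- amount of target at the outlet or at the end, in percent of the substrate put in, Wednesday's
- amount of target at the outlet or at the end, in percent of the substrate put in, Saturday's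
- amount of target at the outlet or at the end, in percent of the substrate put in, Monday's

We follow rates. On Saturday's, the coupling of substrate with partner to target starts at 4.74 mM/min. Two things slow it. Partner falls to 30.0 mM, a factor of 0.600, since substrate is the limiting reagent. Substrate itself then loses a power of ten every 16.2 min or faster, so by 80 min the coupling rate is down at least 4.94 powers of ten. Target takes a selectivity of 98.9 % of the substrate, and decomposition is far slower than the coupling.

What then moves is the drift of target to isomer of the product B. Its net rate slows as the way back grows, and target tends to 62.5 % of the pair. We call D, the drift decade, the time in which target's excess over that share falls by a power of ten: 131 min. The excess starts at 37.5 %.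

On Saturday's, target is nearly 80 min old, which gives us 70.9 %. Monday's tube gives each slice the same history, so the same figure. On Tuesday's, we take target as born when it is fed, because substrate's mean life with partner at 30.0 mM is 7.03 min, shorter than the feed time. Its mean age is then about 48.0 min, which gives us 77.7 %. We leave Wednesday's tank unreckoned, and among the others we choose Tuesday's, ahead of Saturday's and Monday's by 6.8 percentage points.

The forecast also names Tuesday's, with 79.5 %, 71.3 %, 71.8 % and 71.8 % for Tuesday's, Wednesday's, Saturday's and Monday's, since feeding “makes the target on average much younger”. Its figures stand above ours for Tuesday's and Saturday's.

The simulation gives Tuesday's as best, with 79.5 %, 71.3 %, 71.8 % and 71.8 % in the same order. On Saturday's, substrate's half-life by the coupling alone, partner as charged, is 2.9 min, shorter than target's 110 min by the forward drift alone, and target's age is about 0.611 of D there against about 0.366 of D on average on Tuesday's. Left until 800 min, Tuesday's mean age reaches 5.88 D, where D puts target at 61.8 %, and the run reads 61.8 %.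

All constants were chosen freely; the rest is arithmetic.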